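Amounts first: at 8.00 d in epsilon 84.7% of the substrate still stands, and at 8.00 d in zeta 17.9%, although the zeta flask was charged with 3.3 equiv of partner. Substrate has nearly stopped falling in both, so the books to keep are those of the partner, which by the steps thought possible adds to substrate to give single product, adds to that to give double product, and also decomposes by itself.

in all of them: substrate 0.010 M

| run | partner | capture agent | remark | time |
|---|---|---|---|---|
| epsilon | 0.36 equiv | 0.20 mM | run made earlier |  |
| zeta | 3.3 equiv | 0.20 mM | run made earlier |  |
| Saturday's | 4.00 equiv | 0.200 mM |  | 12 d |
| Sunday's | 1.20 equiv | 0.200 mM |  | 12 d |
| Friday's | 0.500 equiv | 0.200 mM |  | 12 d |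

| run | time / d | single product / % | double product / % | substrate / % |
|---|---|---|---|---|
| epsilon | 0.625 | 6.0 | 1.0 | 92.6 |
| epsilon | 1.25 | 8.8 | 1.9 | 89.0 |
| epsilon | 2.50 | 11.8 | 2.0 | 86.5 |
| epsilon | 4.00 | 11.7 | 2.7 | 85.6 |
| epsilon | 8.00 | 11.4 | 2.7 | 84.7 |
| zeta | 1.67 | 22.3 | 46.6 | 29.5 |
| zeta | 3.00 | 18.6 | 57.7 | 22.6 |
| zeta | 5.00 | 17.3 | 62.5 | 20.3 |
| zeta | 6.00 | 16.0 | 62.8 | 18.8 |
| zeta | 8.00 | 16.0 | 62.6 | 17.9 |

(each reading ± 0.5 percentage points)

- for double product the crystals are counted in
- as a solid, counted per litre of solution: crystals
- the analysis behind the earlier runs scatters by 0.5 percentage points, standard deviation
- steps thought possible: crystals <-> double product; partner + single product -> double product + released group; partner -> decomposed reagent; substrate + partner -> single product + released group; single product + capture agent -> trapped intermediate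

- which of these holds the largest part of the substrate at the end of Saturday's (double product / substrate / single product)
- which of these holds the largest part of the substrate at the end of Sunday's (double product / substrate / single product)
- which of these holds the largest part of the substrate at the end of Friday's (double product / substrate / single product)
- how much single product is there at the end of Sunday's, in percent of the substrate charged

The ledger has three entries. Let a be the fraction of substrate left and f the fraction gone: each unit gone took one partner, whether it now sits as single product or, after meeting the capture agent, as trapped intermediate. Each unit of double product, D, took a second, and the remainder decomposed, so the wasted equivalents are w = equiv − f − D. If substrate falls in proportion to substrate times partner and decomposition goes with partner, then at one substrate concentration partner and time cancel, and you should watch the waste gauge g, defined as −ln a per equivalent wasted. Epsilon gives w = 0.180 equiv and 0.923; zeta gives 1.85 equiv and 0.928. These nearly agree, so freeze g at 0.925.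

For Sunday's, take the second addition's rate constant as 2 times the first, which makes D = f² and single product af. Guess that half of the charge is wasted: then a = 57.4%, and the entries total 1.21 equiv against 1.20 equiv charged, so the books nearly close. Single product comes to 22.5% once the capture agent's share is taken off. The forecast reads “about 0.93 per equiv wasted in both runs” and names double product, substrate and substrate for Saturday's, Sunday's and Friday's, with 22% single product on Sunday's; its substrate of 58% differs slightly from this reckoning.

    crystals ⇌ double product, rate k1*(cs1 - [double product]) while solid is left; crystals form when [double product] > cs1 (solubility = 7.10 mM, k = 0.145 /h)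
    partner + single product → double product + released group (k = 3.22 /M/h)
    partner → decomposed reagent (k = 0.0185 /h)
    substrate + partner → single product + released group (k = 1.73 /M/h)
    single product + capture agent → trapped intermediate (k = 24.4 /M/h)

Sunday's gives 24.1% single product, and 24.1% after 120 d, with partner at 0% by 12.0 d; the largest holder is double product in Saturday's, substrate in Sunday's and substrate in Friday's, as forecast. Sunday's substrate of 57.0% and g give w = 0.607 equiv, and the decomposed reagent stands at 0.601 equiv. In the neighbouring flask with 4.80 equiv of partner, substrate at 6.06% gives w = 3.03 equiv, and its decomposed reagent stands at 3.00 equiv.

The runs are simulated for an exercise; scatter was added.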